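## Retrosynthetic overview

1. Target ⇒ acetonide-protected 3,6-dibenzoate ⇒ regioselective benzoylation of a cis-enediol triol ⇒ O–O reduction of a bicyclic endoperoxide.
2. Key step: the endoperoxide ⇒ [4+2] addition of singlet oxygen to an arene-hydrate-type cyclohexadiene (the trans-1,2-dihydrodiol of benzyl alcohol, masked as a spiro-acetonide) on the face of its free hydroxyl; C3–O and C6–O are set together.
3. Diene ⇒ cyclohexene by bromination and double dehydrobromination; trans C1–O/C2–O ⇒ benzoate opening of an oxirane that stands in for the arene 1,2-oxide.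
4. Oxirane ⇒ Sharpless epoxidation of 2,5-dihydrobenzyl alcohol ⇒ Birch reduction of benzyl alcohol.
5. Ring order: carbocycle taken from the arene; oxirane (opened); dioxolane (protecting ring); 1,2-dioxane ring of the endoperoxide (opened by O–O reduction).

Assumption: the presumed biogenesis is taken to be the arene-oxide pathway of a shikimate-derived benzyl unit, that is ipso/ortho oxirane, trans opening, then 1,4-addition of dioxygen across the remaining diene, O–O reduction and benzoyl transfer.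

Numbering: target C1 = quaternary carbinol carbon, C2 = CH(OH), C3 and C6 = CH(OBz), C7 = CH2OH. In the spiro intermediates C5 = target C1, C6 = C2, C7 = C3, C10 = C6 and C4 = C7.

## Route

Step 1
Reactants: 1 benzyl alcohol
Product: 2 (cyclohexa-1,4-dien-1-yl)methanol
Conditions: Li, NH3 (l), THF, EtOH, −78 °C; then NH4Cl
Reagents that add atoms: none
Why: Birch reduction, in which the lithium alkoxide formed in situ suppresses benzylic C–O hydrogenolysis and the carbon bearing the hydroxymethyl group ends up on a double bond of the skipped diene; no stereocenter is formed.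

Step 2
Reactants: 2 (cyclohexa-1,4-dien-1-yl)methanol
Product: 3 [(1S,6S)-7-oxabicyclo[4.1.0]hept-3-en-1-yl]methanol
Conditions: Ti(OiPr)4 (10 mol %), L-(+)-diisopropyl tartrate (12 mol %), t-BuOOH, 4 Å molecular sieves, CH2Cl2, −25 °C
Reagents that add atoms: tert-butyl hydroperoxide, CC(C)(C)OO
Why: Sharpless asymmetric epoxidation, in which the titanium tartrate binds the allylic alcohol so that only that alkene is oxidised and L-(+)-tartrate gives the (1S,6S)-oxirane (about 90–95% ee expected), which fixes target C1 and is the stable stand-in for the arene 1,2-oxide.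

Step 3
Reactants: 3 [(1S,6S)-7-oxabicyclo[4.1.0]hept-3-en-1-yl]methanol
Product: 4 (1R,6S)-6-hydroxy-6-(hydroxymethyl)cyclohex-3-en-1-yl benzoate
Conditions: Ti(OiPr)4 (1.5 equiv), PhCO2H (1.3 equiv), CH2Cl2, 0 °C → rt
Reagents that add atoms: benzoic acid, OC(=O)c1ccccc1
Why: Titanium-mediated regioselective opening of a 2,3-epoxy alcohol (Sharpless C-3 opening), in which benzoate attacks the secondary ring carbon of the chelated oxirane with inversion and so sets target C2 trans to the retained tertiary C1–O.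

Step 4
Reactants: 4 (1R,6S)-6-hydroxy-6-(hydroxymethyl)cyclohex-3-en-1-yl benzoate
Product: 5 (5S,6R)-2,2-dimethyl-1,3-dioxaspiro[4.5]dec-8-en-6-yl benzoate
Conditions: 2,2-dimethoxypropane, PPTS (cat.), CH2Cl2, rt
Reagents that add atoms: 2,2-dimethoxypropane, COC(C)(C)OC
Why: Acid-catalysed transacetalisation, in which the only free hydroxyls are the tertiary/primary 1,2-diol and these close to the spiro-dioxolane; no stereocenter is touched.

Step 5
Reactants: 5 (5S,6R)-2,2-dimethyl-1,3-dioxaspiro[4.5]dec-8-en-6-yl benzoate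
Product: 8 (5S,6R)-2,2-dimethyl-1,3-dioxaspiro[4.5]deca-7,9-dien-6-ol, via trans-dibromide 6 (not isolated), via diene benzoate 7 (not isolated)
Conditions: Br2, CH2Cl2, −78 °C; then DBU, THF, 60 °C; then K2CO3 (cat.), MeOH, rt
Reagents that add atoms: none
Why: Anti bromination of the isolated alkene, double E2 dehydrobromination to the conjugated diene (aromatisation is blocked by the quaternary spiro carbon) and base-catalysed transesterification that removes the benzoate, which until then kept the C6 oxygen from capturing the bromonium ion; both stereocenters are untouched.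

Step 6
Reactants: 8 (5S,6R)-2,2-dimethyl-1,3-dioxaspiro[4.5]deca-7,9-dien-6-ol
Product: 10 (5R,6R,7R,10S)-2,2-dimethyl-1,3-dioxaspiro[4.5]dec-8-ene-6,7,10-triol, via endoperoxide 9 (not isolated)
Conditions: O2, tetraphenylporphyrin (cat.), visible light, CH2Cl2, −30 °C; then Zn, AcOH, 0 °C
Reagents that add atoms: dioxygen, O=O
Why: [4+2] cycloaddition of singlet oxygen (Schenck-type photooxygenation), steered to the face of the free allylic hydroxyl by hydrogen bonding in a non-donor solvent and away from the allylic acetal oxygen, forms the endoperoxide and sets both new C–O stereocenters cis to the C6 hydroxyl, after which zinc cleaves only the O–O bond.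

Step 7
Reactants: 10 (5R,6R,7R,10S)-2,2-dimethyl-1,3-dioxaspiro[4.5]dec-8-ene-6,7,10-triol
Product: 11 (5S,6R,7R,10S)-6-hydroxy-2,2-dimethyl-1,3-dioxaspiro[4.5]dec-8-ene-7,10-diyl dibenzoate
Conditions: BzCl (2.1 equiv), pyridine, CH2Cl2, −40 → −10 °C
Reagents that add atoms: benzoyl chloride, O=C(Cl)c1ccccc1
Why: Regioselective acylation, in which the two allylic hydroxyls at C7 and C10 react before the C6 hydroxyl that is flanked by the spiro quaternary carbon and, after the first acylation, by an acyloxy-bearing carbon.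

Step 8
Reactants: 11 (5S,6R,7R,10S)-6-hydroxy-2,2-dimethyl-1,3-dioxaspiro[4.5]dec-8-ene-7,10-diyl dibenzoate
Product: 12 (1S,4R,5R,6S)-5,6-dihydroxy-6-(hydroxymethyl)cyclohex-2-ene-1,4-diyl dibenzoate (target)
Conditions: AcOH–H2O (4:1), 40 °C
Reagents that add atoms: none
Why: Acid-catalysed acetal hydrolysis, under which the benzoates are stable and acyl migration is slow, so all four stereocenters arrive unchanged.

## Compound list

1 | benzyl alcohol | OCc1ccccc1 | starting material
2 | (cyclohexa-1,4-dien-1-yl)methanol | OCC1=CCC=CC1 | intermediate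
3 | [(1S,6S)-7-oxabicyclo[4.1.0]hept-3-en-1-yl]methanol | OC[C@@]12CC=CC[C@@H]1O2 | intermediate
4 | (1R,6S)-6-hydroxy-6-(hydroxymethyl)cyclohex-3-en-1-yl benzoate | OC[C@@]1(O)CC=CC[C@H]1OC(=O)c1ccccc1 | intermediate
5 | (5S,6R)-2,2-dimethyl-1,3-dioxaspiro[4.5]dec-8-en-6-yl benzoate | CC1(C)OC[C@@]2(O1)CC=CC[C@H]2OC(=O)c1ccccc1 | intermediate
6 | (5S,6R)-8,9-dibromo-2,2-dimethyl-1,3-dioxaspiro[4.5]decan-6-yl benzoate, trans-8,9-dibromide (both trans diastereomers form; one is drawn) | CC1(C)OC[C@@]2(O1)C[C@H](Br)[C@@H](Br)C[C@H]2OC(=O)c1ccccc1 | intermediate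
7 | (5S,6R)-2,2-dimethyl-1,3-dioxaspiro[4.5]deca-7,9-dien-6-yl benzoate | CC1(C)OC[C@@]2(O1)C=CC=C[C@H]2OC(=O)c1ccccc1 | intermediate
8 | (5S,6R)-2,2-dimethyl-1,3-dioxaspiro[4.5]deca-7,9-dien-6-ol | CC1(C)OC[C@@]2(O1)C=CC=C[C@H]2O | intermediate
9 | (1'S,4S,4'R,8'R)-2,2-dimethylspiro[1,3-dioxolane-4,7'-[2,3]dioxabicyclo[2.2.2]oct[5]en]-8'-ol; the peroxide bridge is cis to the hydroxyl and to the dioxolane CH2, trans to the dioxolane oxygen | CC1(C)OC[C@@]2(O1)[C@@H]3C=C[C@@H](OO3)[C@H]2O | intermediate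
10 | (5R,6R,7R,10S)-2,2-dimethyl-1,3-dioxaspiro[4.5]dec-8-ene-6,7,10-triol (all three hydroxyls cis) | CC1(C)OC[C@@]2(O1)[C@@H](O)C=C[C@@H](O)[C@H]2O | intermediate
11 | (5S,6R,7R,10S)-6-hydroxy-2,2-dimethyl-1,3-dioxaspiro[4.5]dec-8-ene-7,10-diyl dibenzoate | CC1(C)OC[C@@]2(O1)[C@@H](OC(=O)c1ccccc1)C=C[C@@H](OC(=O)c1ccccc1)[C@H]2O | intermediate
12 | (1S,4R,5R,6S)-5,6-dihydroxy-6-(hydroxymethyl)cyclohex-2-ene-1,4-diyl dibenzoate | O=C(O[C@H]1C=C[C@@H](OC(=O)c2ccccc2)[C@@H](O)[C@@]1(O)CO)c1ccccc1 | target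

## Step count and risks

Total step count: 8. Longest linear sequence: 8 steps (fully linear from benzyl alcohol).

The three steps most likely to fail:

**Step 5.** The risks are capture of the bromonium ion by a neighbouring oxygen, 1,4-elimination toward C6 that would give a dienyl ester, and loss of the acid-sensitive dienol 8. The fallback sets out from 5 and comes back at 7. A Schenck ene reaction of 5 (O2, tetraphenylporphyrin, visible light, CH2Cl2) gives the two allylic hydroperoxides (5S,6R)-9-hydroperoxy-2,2-dimethyl-1,3-dioxaspiro[4.5]dec-7-en-6-yl benzoate F1 and (5S,6R)-8-hydroperoxy-2,2-dimethyl-1,3-dioxaspiro[4.5]dec-9-en-6-yl benzoate F2. PPh3 reduces them in the flask to the allylic alcohols (5S,6R)-9-hydroxy-2,2-dimethyl-1,3-dioxaspiro[4.5]dec-7-en-6-yl benzoate F3 and (5S,6R)-8-hydroxy-2,2-dimethyl-1,3-dioxaspiro[4.5]dec-9-en-6-yl benzoate F4. Burgess reagent (toluene, 60 °C) dehydrates both, each having only one set of hydrogens available for elimination, to the same diene 7, which is then methanolysed to 8 as before.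

**Step 6.** This is the boldest step: the hydroxyl-directed face must win over the face next to the acetal oxygen, which sterically is the smaller one; attack on the wrong face gives the 7,10-bis-epimer. The fallback sets out from 8 and comes back at 11. VO(acac)2 (cat.) and t-BuOOH in CH2Cl2 at 0 °C epoxidise the alkene next to the carbinol strictly cis to the hydroxyl and give the 7,8-epoxide of 8 with the oxirane cis to the 6-hydroxyl, 2,2-dimethylspiro[1,3-dioxolane-4,3'-[7]oxabicyclo[4.1.0]hept[4]en]-2'-ol F5. Pd(PPh3)4 (zerovalent palladium) and benzoic acid in THF then open the vinyl oxirane with overall 1,4-syn addition (ionisation with inversion, external benzoate attack with inversion) to (5S,6R,7R,10S)-6,7-dihydroxy-2,2-dimethyl-1,3-dioxaspiro[4.5]dec-8-en-10-yl benzoate F6. Benzoylation of its allylic 7-hydroxyl (BzCl, pyridine, −40 °C) gives 11.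

**Step 7.** The risk is that the 6-hydroxyl competes, giving the 6,7- or 6,10-dibenzoate or the tribenzoate. The fallback sets out from 9, now isolated by leaving out the zinc, and comes back at 12. Et3SiOTf and 2,6-lutidine (CH2Cl2, −78 °C) cap the only free hydroxyl to give the triethylsilyl ether of 9, 2,2-dimethyl-8'-[(triethylsilyl)oxy]spiro[1,3-dioxolane-4,7'-[2,3]dioxabicyclo[2.2.2]oct[5]ene] F7. Thiourea in MeOH reduces the peroxide to (5R,6R,7R,10S)-2,2-dimethyl-6-[(triethylsilyl)oxy]-1,3-dioxaspiro[4.5]dec-8-ene-7,10-diol F8. Exhaustive benzoylation (BzCl, DMAP, pyridine) gives (5R,6R,7R,10S)-2,2-dimethyl-6-[(triethylsilyl)oxy]-1,3-dioxaspiro[4.5]dec-8-ene-7,10-diyl dibenzoate F9. The aqueous acetic acid of step 8 then removes the acetonide and the silyl ether together to give 12.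

## Further compounds

F1 | step 5 | (5S,6R)-9-hydroperoxy-2,2-dimethyl-1,3-dioxaspiro[4.5]dec-7-en-6-yl benzoate (C9 epimers) | CC1(C)OC[C@@]2(O1)CC(OO)C=C[C@H]2OC(=O)c1ccccc1
F2 | step 5 | (5S,6R)-8-hydroperoxy-2,2-dimethyl-1,3-dioxaspiro[4.5]dec-9-en-6-yl benzoate (C8 epimers) | CC1(C)OC[C@@]2(O1)C=CC(OO)C[C@H]2OC(=O)c1ccccc1
F3 | step 5 | (5S,6R)-9-hydroxy-2,2-dimethyl-1,3-dioxaspiro[4.5]dec-7-en-6-yl benzoate (C9 epimers) | CC1(C)OC[C@@]2(O1)CC(O)C=C[C@H]2OC(=O)c1ccccc1
F4 | step 5 | (5S,6R)-8-hydroxy-2,2-dimethyl-1,3-dioxaspiro[4.5]dec-9-en-6-yl benzoate (C8 epimers) | CC1(C)OC[C@@]2(O1)C=CC(O)C[C@H]2OC(=O)c1ccccc1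
F5 | step 6 | 2,2-dimethylspiro[1,3-dioxolane-4,3'-[7]oxabicyclo[4.1.0]hept[4]en]-2'-ol, oxirane cis to the hydroxyl | CC1(C)OC[C@@]2(O1)C=C[C@H]3O[C@H]3[C@H]2O
F6 | step 6 | (5S,6R,7R,10S)-6,7-dihydroxy-2,2-dimethyl-1,3-dioxaspiro[4.5]dec-8-en-10-yl benzoate | CC1(C)OC[C@@]2(O1)[C@@H](OC(=O)c1ccccc1)C=C[C@@H](O)[C@H]2O
F7 | step 7 | 2,2-dimethyl-8'-[(triethylsilyl)oxy]spiro[1,3-dioxolane-4,7'-[2,3]dioxabicyclo[2.2.2]oct[5]ene], configuration as in 9 | CC1(C)OC[C@@]2(O1)[C@@H]3C=C[C@@H](OO3)[C@H]2O[Si](CC)(CC)CC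
F8 | step 7 | (5R,6R,7R,10S)-2,2-dimethyl-6-[(triethylsilyl)oxy]-1,3-dioxaspiro[4.5]dec-8-ene-7,10-diol | CC1(C)OC[C@@]2(O1)[C@@H](O)C=C[C@@H](O)[C@H]2O[Si](CC)(CC)CC
F9 | step 7 | (5R,6R,7R,10S)-2,2-dimethyl-6-[(triethylsilyl)oxy]-1,3-dioxaspiro[4.5]dec-8-ene-7,10-diyl dibenzoate | CC1(C)OC[C@@]2(O1)[C@@H](OC(=O)c1ccccc1)C=C[C@@H](OC(=O)c1ccccc1)[C@H]2O[Si](CC)(CC)CC
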